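The readings were generated by integration from invented constants.

At the last reading of the dawn run, 3.00 d, the substrate has lost 25.0 % of its charge and the target stands at 21 %, and I reckon from these two readings.

| flask | substrate | solid reagent | remark | time |
|---|---|---|---|---|
| summer | 14 mM | 14 mM | run made earlier |  |
| dawn | 54 mM | 14 mM | run made earlier |  |
| theta | 20 mM | 14.0 mM |  | 6.0 d |
| gamma | 80 mM | 14.0 mM |  | 10 d |

| run | time / d | target / % | substrate / % |
|---|---|---|---|
| summer | 0.167 | 1 | 97 |
| summer | 0.500 | 1 | 102 |
| summer | 0.833 | 0 | 102 |
| summer | 1.25 | 0 | 100 |
| summer | 1.67 | 3 | 98 |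
| summer | 2.50 | 7 | 97 |
| summer | 3.00 | 13 | 86 |
| dawn | 0.250 | 0 | 102 |
| dawn | 0.333 | 2 | 103 |
| dawn | 0.500 | 0 | 99 |
| dawn | 0.833 | 0 | 102 |
| dawn | 1.25 | 1 | 99 |
| dawn | 2.08 | 14 | 78 |
| dawn | 3.00 | 21 | 75 |

(each reading ± 2 percentage points)

- solid, in amounts per volume of the solution: solid reagent
- at the start none of the solid reagent is in solution
- a reading or a percentage of target counts all its forms, free or not

- which one finishes higher in amount of target, in percent of the substrate charged ("neither" within 2 percentage points) (theta / gamma / neither)
- amount of target at the end, in percent of the substrate charged, theta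
- amount of target at the end, in percent of the substrate charged, gamma

In the dawn run the solid reagent is 25.9 % of the substrate charged, close to that loss. In gamma the same fraction is 17.5 % and in theta 70.0 %. I call this fraction the reagent ceiling: the charge of solid reagent over the charge of substrate, which is the most substrate a flask can lose if each solid reagent takes one substrate. In gamma the solid reagent would then be the limiting reagent.

The target in the dawn run lags the substrate loss by 4 percentage points, and although each reading scatters by 2 points, I treat this gap as a small correction: in those two readings 16.0 % of the lost substrate does not appear as target. With that share taken off the ceiling, my reckoning for gamma is near 14.7 %. Theta has the higher ceiling, and the summer run already reads 13 % at 3.00 d, so I expect theta to finish higher.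

The forecast also names theta, with theta at 45 % (32 % to 62 %) and gamma at 18 % (14 % to 32 %), above my figure for gamma, saying “the reagent should cap it”.

The flasks give theta: theta 51.2 %, gamma 13.3 %.

    substrate + coupling partner + by-product → target + 2 by-product (k = 0.190 M⁻² s⁻¹)
    substrate + coupling partner → target + by-product (k = 3.80 × 10⁻⁶ M⁻¹ s⁻¹)
    coupling partner + target ⇌ idle adduct, settled at all times (K = 100 M⁻¹)
    target ⇌ isomer of the product (K = 0.320, k = 7.10 × 10⁻⁵ s⁻¹)
    solid reagent ⇌ coupling partner, rate k5*(cs5 - [coupling partner]) while solid is left; crystals form when [coupling partner] > cs5 (solubility = 17.0 mM, k = 4.80 × 10⁻⁶ s⁻¹)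

In gamma, free target has a half-life of 0.11 d towards the isomer of the product by the forward rate alone at 1.22 d, far shorter than gamma's 10 d. Gamma ends with target 13.3 % and isomer of the product 4.24 %, together 17.5 % against the ceiling 17.5 %, and the ceiling divided by one plus the equilibrium constant of target to isomer of the product, 1.32, gives 13.3 %. In a flask like gamma but with 35 mM of solid reagent, the ceiling 43.8 % divided the same way gives 33.1 %, and that flask holds 33.1 % of target.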